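The plan cuts the oxepine ring at the aryl–O and aryl–CH2 bonds and keeps the bornane C2–O bond throughout. With its carbonyl carbon read as C6, (1S,4S)-camphor delivers C1, C4 and C7. In the boat-shaped ring C1–C6, the endo arm on C6 and the endo hydrogen on C2 lie 1,3-syn on the concave face, and the key step exploits this contact. The alkoxy radical of (bornan-2-endo-yl)methanol removes that hydrogen. Oxidative closure then gives a bridging tetrahydrofuran: one C–O bond, one ring and the C2 stereocentre in one operation. Lactone formation, aryllithium addition and ketone-activated SNAr later close the oxepine.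

Key step: step 5

Labels: bornane atoms carry the numbers of the target (C1 methyl-bearing bridgehead, C2 oxygen-bearing, C4 bridgehead CH, C6 bearing the benzylic carbon, C7 CMe2). Arene carbons are a (isovaleryl), b (OH), c (CHO), d (O–C2), e (benzylic carbon), f (OH).

Remark: electrophiles and lithium bases are assumed to prefer position c, next to the tied-back ring oxygen. Position a lies between two methoxy groups, one of them pushed by the e substituent. The formyl group is therefore placed first and the isovaleryl group second.

Step 1
Reactants: 1 (1S,4S)-(−)-camphor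
Product: 3 (1S,4S)-1,7,7-trimethylbicyclo[2.2.1]hept-2-en-2-yl trifluoromethanesulfonate, via lithium enolate 2 (not isolated)
Conditions: LDA, THF, −78 to 0 °C; PhNTf2, 0 °C to rt; H2O
Reagents that add atoms: N-phenylbis(trifluoromethanesulfonimide), O=S(=O)(N(c1ccccc1)S(=O)(=O)C(F)(F)F)C(F)(F)F
Why: Enolate O-sulfonylation (vinyl triflate synthesis) should work because camphor can enolise only toward C3 (C1 is quaternary), and the basic medium avoids cationic skeletal shifts, so the two bridgehead centres are carried over unchanged.

Step 2
Reactants: 3 bornenyl triflate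
Product: 4 methyl (1S,4S)-1,7,7-trimethylbicyclo[2.2.1]hept-2-ene-2-carboxylate
Conditions: Pd(OAc)2 (5 mol %), PPh3 (10 mol %), Et3N, CO (1 atm), MeOH–DMF, rt to 50 °C
Reagents that add atoms: carbon monoxide, [C-]#[O+]; methanol, CO
Why: Palladium-catalysed methoxycarbonylation of a vinyl triflate (oxidative addition, CO insertion, methanolysis) installs the carbon that becomes the benzylic carbon without touching a stereocentre.

Step 3
Reactants: 4 unsaturated ester
Product: 6 methyl (1R,2R,4S)-bornane-2-endo-carboxylate, via exo ester 5 (not isolated)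
Conditions: H2 (1 atm), 10 % Pd/C, MeOH, rt; filter; NaOMe, MeOH, reflux
Reagents that add atoms: none
Why: Heterogeneous syn-hydrogenation should come from the endo face, away from the syn C7 methyl, to give exo ester 5, and enolate-mediated epimerisation under thermodynamic control then moves the ester to the endo position, clear of that methyl and of the near-eclipsed C1 methyl; this sets the future C6 centre, and any remaining exo epimer is separated after step 4 and re-equilibrated.

Step 4
Reactants: 6 endo ester
Product: 7 [(1R,2R,4S)-bornan-2-endo-yl]methanol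
Conditions: LiAlH4, Et2O, 0 °C to rt; H2O
Reagents that add atoms: none
Why: Hydride reduction of the ester gives the primary alcohol and leaves the three stereocentres untouched.

Step 5
Reactants: 7 (bornan-2-endo-yl)methanol
Product: 10 (1R,3S,6R,7R)-7,8,8-trimethyl-4-oxatricyclo[4.2.1.0^3,7]nonane (tetrahydrofuran bridging endo C2–O and the endo CH2 on C6), via hypoiodite 8 (not isolated), via exo iodide 9 (not isolated)
Conditions: PhI(OAc)2 (1.5 equiv), I2 (1 equiv), cyclohexane, visible light (tungsten lamp), 25–40 °C
Reagents that add atoms: none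
Why: Acetyl hypoiodite formed from PhI(OAc)2 and I2 turns 7 into hypoiodite 8, light breaks the O–I bond, the alkoxy radical takes the endo hydrogen of C2 through a six-membered transition state (1,5-hydrogen transfer), and the C2 radical picks up iodine on the exo side, the endo side being occupied by the hydroxymethyl arm, to give 9, whose iodide is expelled by the hydroxyl group. The closest known reaction type is the Suárez hypoiodite reaction, which converts rigid steroid and terpenoid alcohols into tetrahydrofurans. The single new ring (O, CH2, C6, C1, C2) closes in the 5-exo-tet mode, with oxygen arriving on the endo face anti to the exo C–I bond, the same trajectory as in the iodolactonisation of endo-norbornenecarboxylic acids. The new C2 stereocentre is controlled by the one-carbon tether on endo C6, which reaches only the endo face of C2, so an exo C–O bond cannot form. The step needs site selectivity among the δ-hydrogens: the endo C2–H is secondary and runs parallel to the C6–CH2 bond about 2.4 Å away, whereas the C1-methyl hydrogens are primary and skewed by roughly 80°, and the C4–H points away from the radical. The non-polar solvent should keep the closure concerted rather than ionic, which disfavours a 2-bornyl cation and its Wagner–Meerwein shift.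

Step 6
Reactants: 10 tricyclic ether
Product: 11 (1R,3S,6R,7R)-7,8,8-trimethyl-4-oxatricyclo[4.2.1.0^3,7]nonan-5-one (γ-lactone, C=O on the former CH2)
Conditions: RuCl3·xH2O (5 mol %), NaIO4 (4 equiv), EtOAc–MeCN–H2O, rt
Reagents that add atoms: sodium periodate, [Na+].[O-]I(=O)(=O)=O
Why: Ruthenium tetroxide oxidation of a cyclic ether to a lactone should attack the open O–CH2 group rather than the exo C2–H, a methine shielded by the syn C7 methyl and the quaternary C1, and the bridgehead C4–H is inert.

Step 7
Reactants: 12 1-fluoro-3,5-dimethoxybenzene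
Product: 13 2-bromo-1-fluoro-3,5-dimethoxybenzene
Conditions: NBS (1.0 equiv), MeCN, 0 °C to rt
Reagents that add atoms: N-bromosuccinimide, O=C1CCC(=O)N1Br
Why: Electrophilic aromatic bromination goes ortho to one methoxy group and para to the other, next to the small fluorine, and avoids the crowded position between the two methoxy groups.

Step 8
Reactants: 13 aryl bromide; 11 lactone
Product: 16 (2-fluoro-4,6-dimethoxyphenyl)(2-endo-hydroxybornan-6-endo-yl)methanone (target numbering; drawn open, may rest as its lactol), via aryllithium 14 (not isolated), via lithium lactolate 15 (not isolated)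
Conditions: 13, n-BuLi, THF, −78 °C; 11, −78 °C; AcOH, −78 °C
Reagents that add atoms: none
Why: Bromine–lithium exchange followed by acyl substitution on the lactone should stop at one addition because lactolate 15 holds until the cold quench and the two ortho substituents hinder a second attack, while −78 °C prevents loss of LiF from 14; the C2–O bond and all four stereocentres stay intact.

Step 9
Reactants: 16 hydroxy ketone
Product: 18 oxepinone (seven-membered ring O–Cd–Ce–C(=O)–C6–C1–C2; OMe at b and f, H at a and c; O endo on C2, acyl carbon endo on C6), via potassium alkoxide 17 (not isolated)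
Conditions: KHMDS (1.2 equiv), THF–DMF, 0 to 60 °C
Reagents that add atoms: none
Why: Intramolecular SNAr (addition–elimination) at the fluorine-bearing carbon d, activated by the ortho ketone, closes the seven-membered ring from the C2 alkoxide, so the C2–O bond is never broken, and base-induced epimerisation at C6 is harmless because only the endo epimer can cyclise and the ring then locks it.

Step 10
Reactants: 18 oxepinone
Product: 20 dimethoxy oxepine (as 18 with CH2 in place of C=O), via benzylic alcohol 19 (not isolated)
Conditions: Et3SiH (5 equiv), TFA, CH2Cl2, 0 °C to rt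
Reagents that add atoms: none
Why: Ionic hydrogenation of an electron-rich aryl ketone gives alcohol 19 by hydride transfer, and this ionises to a cation stabilised by three ring oxygens that should be reduced again faster than it can lose a proton or rearrange.

Step 11
Reactants: 20 dimethoxy oxepine
Product: 22 c-formyl dimethoxy oxepine (CHO between the ring oxygen at d and the methoxy group at b), via iminium chloride 21 (not isolated)
Conditions: POCl3, DMF, 0 to 60 °C; ice–water
Reagents that add atoms: N,N-dimethylformamide, CN(C)C=O; water, O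
Why: Vilsmeier–Haack formylation should choose position c, which is para to the coplanar f-methoxy group and flanked by a ring oxygen whose alkyl group is tied back, over position a, crowded by two methoxy groups; 5,7-dialkoxychromans and 4,6-dimethoxyindoles show the same preference towards electrophiles.

Step 12
Reactants: 22 aldehyde; 23 isovaleraldehyde
Product: 27 a-(1-hydroxy-3-methylbutyl)-c-formyl dimethoxy oxepine (carbinol epimers), via amino alkoxide 24 (not isolated), via aryllithium 25 (not isolated), via dilithium dialkoxide 26 (not isolated)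
Conditions: MeNHCH2CH2NMe2, n-BuLi, THF, −20 °C; 22; n-BuLi (3 equiv), −20 to 0 °C; 23, −78 °C to rt; H2O
Reagents that add atoms: none
Why: In situ protection of the aldehyde as α-amino alkoxide 24 followed by directed ortho-metalation removes the only ring hydrogen left, at a between two methoxy groups, so the regiochemistry is fixed by construction, and the configuration of the new carbinol is irrelevant because step 13 destroys it.

Step 13
Reactants: 27 hydroxy aldehyde
Product: 28 di-O-methyl ether of the target (isovaleryl at a, CHO at c, OMe at b and f)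
Conditions: Dess–Martin periodinane, CH2Cl2, rt
Reagents that add atoms: none
Why: Dess–Martin oxidation converts the secondary benzylic alcohol into the aryl ketone under neutral conditions and leaves the aldehyde and the ethers alone.

Step 14
Reactants: 28 di-O-methyl ether
Product: 29 target CNP0246493.1
Conditions: BCl3 (4 equiv), CH2Cl2, −78 °C to rt; H2O
Reagents that add atoms: none
Why: Chelation-assisted ether cleavage with BCl3 should remove both methyl groups, each on an oxygen ortho to a carbonyl group, by SN2 attack of chloride, whereas C2 of the ring ether is neopentyl-like, closed to backside attack and, with an endo leaving group, slow to ionise.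

Compound list
1 | (1S,4S)-(−)-camphor | O=C1C[C@@H]2CC[C@@]1(C)C2(C)C | starting material
2 | lithium enolate of camphor (C2=C3, O–Li on C2) | [Li]OC1=C[C@@H]2CC[C@@]1(C)C2(C)C | intermediate
3 | (1S,4S)-1,7,7-trimethylbicyclo[2.2.1]hept-2-en-2-yl trifluoromethanesulfonate | FC(F)(F)S(=O)(=O)OC1=C[C@@H]2CC[C@@]1(C)C2(C)C | intermediate
4 | methyl (1S,4S)-1,7,7-trimethylbicyclo[2.2.1]hept-2-ene-2-carboxylate | COC(=O)C1=C[C@@H]2CC[C@@]1(C)C2(C)C | intermediate
5 | methyl (1R,2S,4S)-bornane-2-exo-carboxylate | COC(=O)[C@H]1C[C@@H]2CC[C@@]1(C)C2(C)C | intermediate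
6 | methyl (1R,2R,4S)-bornane-2-endo-carboxylate | COC(=O)[C@@H]1C[C@@H]2CC[C@@]1(C)C2(C)C | intermediate
7 | [(1R,2R,4S)-bornan-2-endo-yl]methanol | OC[C@@H]1C[C@@H]2CC[C@@]1(C)C2(C)C | intermediate
8 | hypoiodite of 7 | IOC[C@@H]1C[C@@H]2CC[C@@]1(C)C2(C)C | intermediate
9 | (6-exo-iodobornan-2-endo-yl)methanol (iodine on the carbon that is C2 of the target) | OC[C@@H]1C[C@@H]2C[C@@H](I)[C@@]1(C)C2(C)C | intermediate
10 | (1R,3S,6R,7R)-7,8,8-trimethyl-4-oxatricyclo[4.2.1.0^3,7]nonane | C1[C@@H]2C[C@@H]3C[C@H](O1)[C@@]2(C)C3(C)C | intermediate
11 | (1R,3S,6R,7R)-7,8,8-trimethyl-4-oxatricyclo[4.2.1.0^3,7]nonan-5-one | O=C1[C@@H]2C[C@@H]3C[C@H](O1)[C@@]2(C)C3(C)C | intermediate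
12 | 1-fluoro-3,5-dimethoxybenzene | COc1cc(F)cc(OC)c1 | starting material
13 | 2-bromo-1-fluoro-3,5-dimethoxybenzene | COc1cc(F)c(Br)c(OC)c1 | intermediate
14 | (2-fluoro-4,6-dimethoxyphenyl)lithium | COc1cc(F)c([Li])c(OC)c1 | intermediate
15 | lithium lactolate from 14 and 11 | [O-]C1(c4c(F)cc(OC)cc4OC)[C@@H]2C[C@@H]3C[C@H](O1)[C@@]2(C)C3(C)C.[Li+] | intermediate
16 | (2-fluoro-4,6-dimethoxyphenyl)(2-endo-hydroxybornan-6-endo-yl)methanone (target numbering) | O=C(c1c(F)cc(OC)cc1OC)[C@@H]2C[C@@H]3C[C@H](O)[C@@]2(C)C3(C)C | intermediate
17 | potassium C2-alkoxide of 16 | O=C(c1c(F)cc(OC)cc1OC)[C@@H]2C[C@@H]3C[C@H]([O-])[C@@]2(C)C3(C)C.[K+] | intermediate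
18 | oxepinone (b,f-dimethoxy, benzylic C=O) | c1c(OC)cc2c(c1OC)C(=O)[C@@H]1C[C@@H]3C[C@H](O2)[C@@]1(C)C3(C)C | intermediate
19 | benzylic alcohol from 18 (carbinol epimers) | c1c(OC)cc2c(c1OC)C(O)[C@@H]1C[C@@H]3C[C@H](O2)[C@@]1(C)C3(C)C | intermediate
20 | dimethoxy oxepine (benzylic CH2) | c1c(OC)cc2c(c1OC)C[C@@H]1C[C@@H]3C[C@H](O2)[C@@]1(C)C3(C)C | intermediate
21 | c-(dimethyliminiomethyl) derivative of 20, chloride | c1c(OC)c(C=[N+](C)C)c2c(c1OC)C[C@@H]1C[C@@H]3C[C@H](O2)[C@@]1(C)C3(C)C.[Cl-] | intermediate
22 | c-formyl dimethoxy oxepine | c1c(OC)c(C=O)c2c(c1OC)C[C@@H]1C[C@@H]3C[C@H](O2)[C@@]1(C)C3(C)C | intermediate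
23 | isovaleraldehyde | CC(C)CC=O | starting material
24 | lithium α-amino alkoxide of 22 | c1c(OC)c(C([O-])N(C)CCN(C)C)c2c(c1OC)C[C@@H]1C[C@@H]3C[C@H](O2)[C@@]1(C)C3(C)C.[Li+] | intermediate
25 | a-lithio derivative of 24 | [Li]c1c(OC)c(C([O-])N(C)CCN(C)C)c2c(c1OC)C[C@@H]1C[C@@H]3C[C@H](O2)[C@@]1(C)C3(C)C.[Li+] | intermediate
26 | dilithium dialkoxide from 25 and 23 | CC(C)CC([O-])c1c(OC)c(C([O-])N(C)CCN(C)C)c2c(c1OC)C[C@@H]1C[C@@H]3C[C@H](O2)[C@@]1(C)C3(C)C.[Li+].[Li+] | intermediate
27 | a-(1-hydroxy-3-methylbutyl)-c-formyl dimethoxy oxepine | CC(C)CC(O)c1c(OC)c(C=O)c2c(c1OC)C[C@@H]1C[C@@H]3C[C@H](O2)[C@@]1(C)C3(C)C | intermediate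
28 | di-O-methyl ether of the target | CC(C)CC(=O)c1c(OC)c(C=O)c2c(c1OC)C[C@@H]1C[C@@H]3C[C@H](O2)[C@@]1(C)C3(C)C | intermediate
29 | CNP0246493.1 | CC(C)CC(=O)c1c(O)c(C=O)c2c(c1O)C[C@@H]1C[C@@H]3C[C@H](O2)[C@@]1(C)C3(C)C | target

Total step count: 14. Longest linear sequence: 13 (steps 1–6 and 8–14).

Steps most likely to fail

Step 5. After iodine transfer the C2–I bond may ionise, and the C1–C6 bond may migrate (Wagner–Meerwein shift) before oxygen closes. Hydrogen abstraction may also stray to the C1 methyl group, or the alkoxy radical may lose formaldehyde by β-scission. The fallback sets out from 6 and comes back at 11. The ester is saponified with KOH in aqueous methanol to bornane-2-endo-carboxylic acid F1. A carboxylate-directed C–H lactonisation follows, with a non-haem iron or manganese catalyst of the PDP type and H2O2. The metal-bound oxo group takes the same endo C2–H and returns oxygen on the same face by rebound. Lactone 11 then forms without a hypoiodite or an alkyl iodide, and steps 4 to 6 are skipped.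

Step 8. Attack of the hindered aryllithium on the lactone carbonyl may be too slow at −78 °C, while warming brings on loss of lithium fluoride. Early collapse of the adduct may also allow a second addition. The fallback sets out from 11 and 14 and comes back at 16. DIBAL-H in toluene at −78 °C reduces 11 to lactol F2. Transmetalation of 14 with MgBr2·OEt2 gives arylmagnesium bromide F3, which tolerates 0 °C. An excess of it adds to the hydroxy aldehyde tautomer of the lactol to give diol F4. MnO2 in CH2Cl2 then oxidises only the benzylic alcohol and returns 16.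

Step 12. Deprotonation at position a may be slow because both flanking methoxy groups are pushed by their other neighbours out of the conformation that binds lithium. Long exposure to butyllithium may also erode the amino alkoxide. The fallback sets out from 22 and comes back at 27, and it replaces C–H deprotonation by halogen–metal exchange. NBS in MeCN brominates the only free ring position to give bromo aldehyde F5. Condensation with N,N'-dimethylethylenediamine gives imidazolidine F6. Bromine–lithium exchange with n-BuLi at −78 °C gives aryllithium F7, which adds to 23 to give carbinol F8. Dilute aqueous acid in the work-up opens the aminal and returns 27.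

Further compounds
F1 | step 5 | (1R,2R,4S)-bornane-2-endo-carboxylic acid | OC(=O)[C@@H]1C[C@@H]2CC[C@@]1(C)C2(C)C
F2 | step 8 | 7,8,8-trimethyl-4-oxatricyclo[4.2.1.0^3,7]nonan-5-ol (lactol, anomers) | OC1[C@@H]2C[C@@H]3C[C@H](O1)[C@@]2(C)C3(C)C
F3 | step 8 | (2-fluoro-4,6-dimethoxyphenyl)magnesium bromide | COc1cc(F)c([Mg]Br)c(OC)c1
F4 | step 8 | (2-fluoro-4,6-dimethoxyphenyl)(2-endo-hydroxybornan-6-endo-yl)methanol (carbinol epimers) | OC(c1c(F)cc(OC)cc1OC)[C@@H]2C[C@@H]3C[C@H](O)[C@@]2(C)C3(C)C
F5 | step 12 | a-bromo-c-formyl dimethoxy oxepine | Brc1c(OC)c(C=O)c2c(c1OC)C[C@@H]1C[C@@H]3C[C@H](O2)[C@@]1(C)C3(C)C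
F6 | step 12 | a-bromo-c-(1,3-dimethylimidazolidin-2-yl) dimethoxy oxepine | Brc1c(OC)c(C4N(C)CCN4C)c2c(c1OC)C[C@@H]1C[C@@H]3C[C@H](O2)[C@@]1(C)C3(C)C
F7 | step 12 | a-lithio-c-(1,3-dimethylimidazolidin-2-yl) dimethoxy oxepine | [Li]c1c(OC)c(C4N(C)CCN4C)c2c(c1OC)C[C@@H]1C[C@@H]3C[C@H](O2)[C@@]1(C)C3(C)C
F8 | step 12 | a-(1-hydroxy-3-methylbutyl)-c-(1,3-dimethylimidazolidin-2-yl) dimethoxy oxepine | CC(C)CC(O)c1c(OC)c(C4N(C)CCN4C)c2c(c1OC)C[C@@H]1C[C@@H]3C[C@H](O2)[C@@]1(C)C3(C)C
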